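**Plan**
1. Retrosynthesis: the C11–O aryl ether is cut first (Mitsunobu). Ring A is then cut at C1–C2 and C4–C5 into 3-methylbutan-2-one (C2–C3–C4 plus the gem-dimethyl group) and a cis-fused enone γ-lactone.
2. The enone lactone (ring B) comes from a Diels–Alder reaction of an (S)-configured α-methylbutenolide (C1, C10, C9, C11) with a 1-amino-3-siloxy diene (C5–C8).
3. Forward: butenolide, then ring B (cycloaddition), then ring A (one-flask Michael–Claisen [3+3] annulation), then redox adjustment, then the aryl ether.
4. Enabling feature: the enone β-carbon C5 (activated by the C7 ketone) and the lactone acyl carbon C1 flank the quaternary C10 as a 1,3-bis-electrophile. The lactone is at once tether, acyl donor and protecting group of the C11 oxygen.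
5. Stereochemistry: the carbinol carbon of (S)-benzyl glycidyl ether directs the cycloaddition (C9, C10). The lactone face directs the Michael step (C5, trans-decalin). LiBH(s-Bu)3 sets the axial C3 alcohol.
6. Helpers removed later: the C1 oxygen (cyclic vinylogous ester, Li/NH3), the C7 oxygen (enol phosphate, Li/NH3), and the CH2OBn carbon with its stereocentre (periodate).

Key step: step 5

Remark: decalin carbons are numbered as in drimanes (C10 angular-methyl carbon, C4 gem-dimethyl carbon, C11 the oxymethylene carbon on C9); C8 is epimerisable before step 6 and is drawn as the expected major epimer.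

**Step 1**
Reactants: 1 (S)-benzyl glycidyl ether; 2 propanoic acid
Product: 4 (5S)-5-[(benzyloxy)methyl]-3-methyldihydrofuran-2(3H)-one (C3 epimer mixture), via hydroxy acid 3 (not isolated)
Conditions: 2, LiN(i-Pr)2 (2.1 equiv), THF/HMPA, 0 °C; then 1, 0 → 40 °C; then aq. HCl; TsOH·H2O (cat.), PhMe, 80 °C
Reagents that add atoms: none
Why: Epoxide opening by a carboxylic acid dianion at the unsubstituted carbon followed by acid-catalysed lactonisation should give the γ-lactone with the carbinol stereocentre of 1 untouched (the α-methyl centre is erased in step 2).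

**Step 2**
Reactants: 4
Product: 6 (S)-5-[(benzyloxy)methyl]-3-methylfuran-2(5H)-one, via selenide 5 (not isolated)
Conditions: LiN(i-Pr)2, THF, −78 °C; PhSeBr; then 30% H2O2, pyridine, CH2Cl2, 0 → 25 °C
Reagents that add atoms: none
Why: α-Selenenylation of the lactone enolate and selenoxide syn-elimination toward the ring hydrogen should give the endocyclic butenolide without touching the γ-stereocentre.

**Step 3**
Reactants: 6; 7 (E)-3-[(tert-butyldimethylsilyl)oxy]-N,N-dimethylbuta-1,3-dien-1-amine
Product: 9 (3S,3aS,7aR)-3-[(benzyloxy)methyl]-7a-methyl-3a,4-dihydro-2-benzofuran-1,5(3H,7aH)-dione, via cycloadduct 8 (not isolated)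
Conditions: PhMe, 100 °C (sealed tube); then 1 M aq. HCl, THF, 0 → 25 °C
Reagents that add atoms: none
Why: Diels–Alder reaction of the electron-rich diene (CH2 terminus to the butenolide β-carbon C9, amino-bearing terminus to the α-carbon C10) on the face anti to the γ-CH2OBn group should set C9 and the quaternary C10 as a cis-fused pair, and acid then hydrolyses the silyl enol ether and eliminates dimethylamine to the enone.

**Step 4**
Reactants: 9
Product: 10 (3S,3aS,4S,7aR)-3-[(benzyloxy)methyl]-4,7a-dimethyl-3a,4-dihydro-2-benzofuran-1,5(3H,7aH)-dione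
Conditions: LiN(i-Pr)2, THF, −78 °C; MeI, DMPU, −78 → −20 °C
Reagents that add atoms: iodomethane, CI
Why: Kinetic deprotonation at C8 (the only enolisable position of the enone) and enolate C-methylation anti to the lactone ring should install the C8 methyl group, whose configuration does not matter because C8 becomes trigonal in step 6.

**Step 5**
Reactants: 10; 11 3-methylbutan-2-one
Product: 14 (5S,8R,9S,10R,11S)-11-[(benzyloxy)methyl]-1,11-epoxydrim-1-ene-3,7-dione (cyclic vinylogous ester), via Michael adduct 12 (not isolated), via hydroxy trione 13 (not isolated)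
Conditions: 11 (5 equiv), KOt-Bu (3 equiv), t-BuOH/THF, 0 → 45 °C; then AcOH; TsOH·H2O (cat.), PhMe, reflux (−H2O)
Reagents that add atoms: none
Why: Proposed new method: KOt-Bu equilibrates the enolates of 11 and the more substituted one adds through C4 to the enone β-carbon C5 (Michael addition); after proton transfer the methyl-side enolate (C2) acylates the lactone carbonyl C1 (Claisen condensation) with expulsion of the C11 alkoxide, and the 1,3-diketone is held as its enolate until acid closes the freed C11 hydroxyl onto C1. The closest known reaction type is the consecutive Michael–Claisen synthesis of 4,4-dimethylcyclohexane-1,3-dione from 3-methylbutan-2-one and an acrylate ester; new is that an enone β-carbon and a lactone acyl carbon on either side of a quaternary carbon serve as the 1,3-bis-electrophile. Ring A closes by a 6-(enolendo)-exo-trig acylation and the dihydrofuran ring of 14 by 5-exo-trig hemiketalisation followed by dehydration. C5 is the only new stereocentre and is set in the Michael step by the cis-fused lactone, which covers the face of C5 syn to the C10–C1 bond so that C4 enters cis to the angular methyl group and the diequatorial C4 and C1 arms then close to the trans-decalin, while C8 equilibrates to the equatorial methyl epimer. The step needs C4 and not C2 as the Michael donor and Michael addition before acylation, which is secured thermodynamically because only this sequence ends in a diketone with an acidic CH2 between its carbonyl groups, so that all other adducts revert by retro-Michael or retro-Claisen reaction (the ring-opened acylation product relactonises through its own alkoxide).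

**Step 6**
Reactants: 14
Product: 15 (5S,9S,10R,11S)-11-[(benzyloxy)methyl]-3-oxo-1,11-epoxydrima-1,7-dien-7-yl diethyl phosphate
Conditions: LiN(i-Pr)2 (0.95 equiv), THF, −78 → 25 °C (enolate equilibration); ClP(O)(OEt)2, TMEDA, 0 °C
Reagents that add atoms: diethyl chlorophosphate, CCOP(=O)(Cl)OCC
Why: Equilibration of the lithium enolate of the only enolisable ketone toward the more substituted C7=C8 isomer and O-phosphorylation (enol phosphate formation) should fix the position of the future alkene, while the vinylogous ester carries no acidic hydrogen.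

**Step 7**
Reactants: 15
Product: 16 (4aR,5S,8aS)-5-[(1S)-1,2-dihydroxyethyl]-1,1,4a,6-tetramethyl-3,4,4a,5,8,8a-hexahydronaphthalen-2(1H)-one
Conditions: Li (15 equiv), NH3/THF, t-BuOH (3 equiv), −78 → −33 °C; isoprene; NH4Cl
Reagents that add atoms: none
Why: Dissolving-metal reduction should in one operation cleave the enol phosphate to the C7=C8 alkene, reduce the β-alkoxy enone with β-elimination of the C11 alkoxide and further reduction to the C3 ketone enolate, and remove the benzyl ether, while the trisubstituted alkene and the enolate-protected ketone survive.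

**Step 8**
Reactants: 16
Product: 18 (2S,4aR,5S,8aS)-5-(hydroxymethyl)-1,1,4a,6-tetramethyl-1,2,3,4,4a,5,8,8a-octahydronaphthalen-2-ol, via aldehyde 17 (not isolated)
Conditions: NaIO4, THF/H2O, 0 °C; extractive work-up; then LiBH(s-Bu)3 (excess), THF, −78 → 0 °C; aq. NH4Cl
Reagents that add atoms: none
Why: Periodate glycol cleavage excises the auxiliary carbon, and LiBH(s-Bu)3 then reduces the aldehyde and attacks the C3 ketone from the equatorial direction to give the axial (3S) alcohol.

**Step 9**
Reactants: 18; 19 scopoletin (7-hydroxy-6-methoxy-2H-chromen-2-one)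
Product: 20 7-{[(1S,4aS,6S,8aR)-6-hydroxy-2,5,5,8a-tetramethyl-1,4,4a,5,6,7,8,8a-octahydronaphthalen-1-yl]methoxy}-6-methoxy-2H-chromen-2-one (target)
Conditions: PPh3, DIAD, THF, 0 → 25 °C
Reagents that add atoms: none
Why: Mitsunobu etherification should engage only the primary C11 alcohol with the acidic 7-hydroxyl group of 19, because the axial C3 alcohol next to the gem-dimethyl carbon is too hindered to react and no stereocentre is involved.

**Compound list**
1 | (S)-benzyl glycidyl ether | C([C@@H]1CO1)OCc1ccccc1 | starting material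
2 | propanoic acid | CCC(=O)O | starting material
3 | (4S)-5-(benzyloxy)-4-hydroxy-2-methylpentanoic acid (C2 epimers) | CC(C[C@H](O)COCc1ccccc1)C(=O)O | intermediate (not isolated)
4 | (5S)-5-[(benzyloxy)methyl]-3-methyldihydrofuran-2(3H)-one (C3 epimers) | CC1C[C@@H](COCc2ccccc2)OC1=O | intermediate
5 | (5S)-5-[(benzyloxy)methyl]-3-methyl-3-(phenylselanyl)dihydrofuran-2(3H)-one (C3 epimers) | CC1([Se]c2ccccc2)C[C@@H](COCc3ccccc3)OC1=O | intermediate (not isolated)
6 | (S)-5-[(benzyloxy)methyl]-3-methylfuran-2(5H)-one | CC1=C[C@@H](COCc2ccccc2)OC1=O | intermediate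
7 | (E)-3-[(tert-butyldimethylsilyl)oxy]-N,N-dimethylbuta-1,3-dien-1-amine | CN(C)/C=C/C(=C)O[Si](C)(C)C(C)(C)C | starting material
8 | (3S,3aS,7aS)-3-[(benzyloxy)methyl]-5-[(tert-butyldimethylsilyl)oxy]-7-(dimethylamino)-7a-methyl-3a,4,7,7a-tetrahydro-2-benzofuran-1(3H)-one (C7 epimers) | C(OCc1ccccc1)[C@@H]3[C@H]1CC(O[Si](C)(C)C(C)(C)C)=CC(N(C)C)[C@@]1(C)C(=O)O3 | intermediate (not isolated)
9 | (3S,3aS,7aR)-3-[(benzyloxy)methyl]-7a-methyl-3a,4-dihydro-2-benzofuran-1,5(3H,7aH)-dione | C(OCc1ccccc1)[C@@H]3[C@H]1CC(=O)C=C[C@@]1(C)C(=O)O3 | intermediate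
10 | (3S,3aS,4S,7aR)-3-[(benzyloxy)methyl]-4,7a-dimethyl-3a,4-dihydro-2-benzofuran-1,5(3H,7aH)-dione | C(OCc1ccccc1)[C@@H]3[C@H]1[C@H](C)C(=O)C=C[C@@]1(C)C(=O)O3 | intermediate
11 | 3-methylbutan-2-one | CC(=O)C(C)C | starting material
12 | (3S,3aS,4S,7R,7aR)-3-[(benzyloxy)methyl]-4,7a-dimethyl-7-(2-methyl-3-oxobutan-2-yl)-3a,4,7,7a-tetrahydro-2-benzofuran-1,5(3H,6H)-dione | C(OCc1ccccc1)[C@@H]3[C@H]1[C@H](C)C(=O)C[C@H](C(C)(C)C(C)=O)[C@@]1(C)C(=O)O3 | intermediate (not isolated)
13 | (4aR,7R,8S,8aR)-8-[(1S)-2-(benzyloxy)-1-hydroxyethyl]-4,4,7,8a-tetramethyl-4a,5,8,8a-tetrahydronaphthalene-1,3,6(2H,4H,7H)-trione | C(OCc1ccccc1)[C@@H](O)[C@H]1[C@@H](C)C(=O)C[C@@H]2C(C)(C)C(=O)CC(=O)[C@]21C | intermediate (not isolated)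
14 | (5S,8R,9S,10R,11S)-11-[(benzyloxy)methyl]-1,11-epoxydrim-1-ene-3,7-dione (enol ether oxygen bridges C1 and C11) | C(OCc1ccccc1)[C@@H]3[C@H]1[C@@H](C)C(=O)C[C@@H]2C(C)(C)C(=O)C=C(O3)[C@]21C | intermediate
15 | (5S,9S,10R,11S)-11-[(benzyloxy)methyl]-3-oxo-1,11-epoxydrima-1,7-dien-7-yl diethyl phosphate | C(OCc1ccccc1)[C@@H]3[C@H]1C(C)=C(OP(=O)(OCC)OCC)C[C@@H]2C(C)(C)C(=O)C=C(O3)[C@]21C | intermediate
16 | (4aR,5S,8aS)-5-[(1S)-1,2-dihydroxyethyl]-1,1,4a,6-tetramethyl-3,4,4a,5,8,8a-hexahydronaphthalen-2(1H)-one | C(O)[C@@H](O)[C@H]1C(C)=CC[C@@H]2C(C)(C)C(=O)CC[C@]21C | intermediate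
17 | (1S,4aS,8aR)-2,5,5,8a-tetramethyl-6-oxo-1,4,4a,5,6,7,8,8a-octahydronaphthalene-1-carbaldehyde | O=C[C@H]1C(C)=CC[C@@H]2C(C)(C)C(=O)CC[C@]21C | intermediate (not isolated)
18 | (2S,4aR,5S,8aS)-5-(hydroxymethyl)-1,1,4a,6-tetramethyl-1,2,3,4,4a,5,8,8a-octahydronaphthalen-2-ol | OC[C@H]1C(C)=CC[C@@H]2C(C)(C)[C@@H](O)CC[C@]21C | intermediate
19 | scopoletin (7-hydroxy-6-methoxy-2H-chromen-2-one) | COc1cc2ccc(=O)oc2cc1O | starting material
20 | 7-{[(1S,4aS,6S,8aR)-6-hydroxy-2,5,5,8a-tetramethyl-1,4,4a,5,6,7,8,8a-octahydronaphthalen-1-yl]methoxy}-6-methoxy-2H-chromen-2-one | COc1cc2ccc(=O)oc2cc1OC[C@H]1C(C)=CC[C@@H]2C(C)(C)[C@@H](O)CC[C@]21C | target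

**Totals**
Total step count: 9. Longest linear sequence: 9 steps (from 1).

**Steps most likely to fail**
1. Step 5 (bears the new-method label). The cascade may divert through acylation of the methyl-side enolate by the lactone before any Michael addition, through reversal of the hindered Michael addition, or through addition to the wrong face of C5. Fallback with known reactions, run stepwise from 10: TiCl4-promoted Mukaiyama–Michael addition of 2-methyl-3-(trimethylsilyloxy)but-2-ene F1 (made from 11 with Me3SiCl, NaI and Et3N in MeCN) in CH2Cl2 at −78 °C should give 12 as an isolated compound, with the donor carbon fixed by the silyl enol ether. KOt-Bu in THF then effects the intramolecular Claisen acylation of the lactone to 13, and TsOH in hot toluene returns the route to 14.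
2. Step 6. Enolisation may go toward C6, or the C6 enolate may open ring A by retro-Michael reaction during equilibration. Fallback from 14: LiBH(s-Bu)3 reduction of the C7 ketone should give the axial alcohol F2; POCl3 in pyridine then eliminates it anti-periplanar to the axial C8 hydrogen to the trisubstituted alkene F3; the Li/NH3 conditions of step 7 convert F3 into 16.
3. Step 9. Conversion may be low, or elimination may compete, at the β-branched primary carbon during the redox condensation. Fallback from 18: selective sulfonylation of the primary alcohol (MsCl, Et3N, CH2Cl2, −20 °C) should give the mesylate F4, which is displaced by the phenoxide of 19 (Cs2CO3, DMF, 60 °C) to return to 20.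

**Further compounds**
F1 | step 5 | 2-methyl-3-(trimethylsilyloxy)but-2-ene | CC(C)=C(C)O[Si](C)(C)C
F2 | step 6 | (5S,7S,8R,9S,10R,11S)-11-[(benzyloxy)methyl]-7-hydroxy-1,11-epoxydrim-1-en-3-one | C(OCc1ccccc1)[C@@H]3[C@H]1[C@@H](C)[C@@H](O)C[C@@H]2C(C)(C)C(=O)C=C(O3)[C@]21C
F3 | step 6 | (5S,9S,10R,11S)-11-[(benzyloxy)methyl]-1,11-epoxydrima-1,7-dien-3-one | C(OCc1ccccc1)[C@@H]3[C@H]1C(C)=CC[C@@H]2C(C)(C)C(=O)C=C(O3)[C@]21C
F4 | step 9 | [(1S,4aS,6S,8aR)-6-hydroxy-2,5,5,8a-tetramethyl-1,4,4a,5,6,7,8,8a-octahydronaphthalen-1-yl]methyl methanesulfonate | CS(=O)(=O)OC[C@H]1C(C)=CC[C@@H]2C(C)(C)[C@@H](O)CC[C@]21C
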